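The cyclopentane is opened at two non-adjacent bonds: the ring-fusion bond between the methyl-bearing quaternary carbon and the fusion CH, and the bond between the side-chain CH and its ring CH2 neighbour. The precursor is an open-chain (Z)-1,5-dien-3-ol carrying a primary tosylate. Its potassium alkoxide undergoes an anionic oxy-Cope shift, and the aldehyde enolate so released alkylates the tosylate, closing the five-membered ring with three contiguous stereocentres in one operation. The step exploits two features: the carbon attached to the cyclopentane CH can be an aldehyde, and the quaternary carbon bears a vinyl group that later becomes the cycloheptene by ring-closing metathesis.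

Key step: step 9

Remark: bicyclic compounds are named on the azulene skeleton (C-1 bears the side chain, C-3a the angular methyl, C-4 the oxygen, C-5/C-6 the epoxide, C-8a the fusion hydrogen); "epoxy" denotes the oxirane bridge.
Remark: (S)-BINOL is assumed to deliver the (R)-carbinol in step 5; if the sense proves opposite, (R)-BINOL is used.

Step 1
Reactants: 1 tert-butyl(but-3-yn-1-yloxy)dimethylsilane
Product: 3 (E)-6-[(tert-butyldimethylsilyl)oxy]-4-methylhex-3-en-1-ol, via alkenylalane 2 (not isolated)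
Conditions: AlMe3, Cp2ZrCl2 (cat.), CH2Cl2, 0 °C to rt; then n-BuLi, THF, −78 °C; oxirane, −78 °C to rt
Reagents that add atoms: trimethylaluminium C[Al](C)C; oxirane C1CO1
Why: Zirconium-catalysed carboalumination (Negishi) adds methyl and aluminium syn across the alkyne and the derived alanate opens oxirane with retention, so the new CH2CH2OH chain should stand cis to methyl (E-alkene).

Step 2
Reactants: 3 (E)-6-[(tert-butyldimethylsilyl)oxy]-4-methylhex-3-en-1-ol
Product: 4 (E)-6-[(tert-butyldimethylsilyl)oxy]-4-methylhex-3-enal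
Conditions: Dess–Martin periodinane, NaHCO3, CH2Cl2, 0 °C; used at once
Reagents that add atoms: none
Why: Buffered Dess–Martin oxidation should give the β,γ-unsaturated aldehyde without moving the double bond into conjugation.

Step 3
Reactants: 5 (S)-3,7-dimethylocta-1,6-diene [(S)-β-citronellene]
Product: 7 (4S)-4-methylhex-5-enal, via ozonide 6 (not isolated)
Conditions: O3 (1.0 equiv), CH2Cl2, −78 °C; then Me2S, −78 °C to rt
Reagents that add atoms: ozone [O-][O+]=O
Why: Chemoselective ozonolysis: the electron-rich trisubstituted alkene reacts much faster than the vinyl group, and reductive work-up of the ozonide leaves the allylic stereocentre untouched.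

Step 4
Reactants: 7 (4S)-4-methylhex-5-enal
Product: 8 (3S)-3-methylhept-1-en-6-yne
Conditions: dimethyl (1-diazo-2-oxopropyl)phosphonate, K2CO3, MeOH, 0 °C to rt
Reagents that add atoms: dimethyl (1-diazo-2-oxopropyl)phosphonate CC(=O)C(=[N+]=[N-])P(=O)(OC)OC
Why: Ohira–Bestmann (Seyferth–Gilbert) homologation should turn the aldehyde into the terminal alkyne under carbonate conditions that cannot touch the remote stereocentre.

Step 5
Reactants: 8 (3S)-3-methylhept-1-en-6-yne; 4 (E)-6-[(tert-butyldimethylsilyl)oxy]-4-methylhex-3-enal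
Product: 10 (3E,6R,11S)-1-[(tert-butyldimethylsilyl)oxy]-3,11-dimethyltrideca-3,12-dien-7-yn-6-ol, via alkynylzinc 9 (not isolated)
Conditions: 8, Et2Zn, Cy2NH, Et2O, rt; then (S)-BINOL (cat.), Ti(OiPr)4 (cat.), 4, rt
Reagents that add atoms: none
Why: BINOL–titanium-catalysed asymmetric addition of the alkynylzinc to the aldehyde should set the (R)-carbinol by reagent control, with the E-alkene and the methyl-bearing centre as spectators.

Step 6
Reactants: 10 (3E,6R,11S)-1-[(tert-butyldimethylsilyl)oxy]-3,11-dimethyltrideca-3,12-dien-7-yn-6-ol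
Product: 11 (3E,6R,7Z,11S)-1-[(tert-butyldimethylsilyl)oxy]-3,11-dimethyltrideca-3,7,12-trien-6-ol
Conditions: H2 (1 atm), Pd/CaCO3 poisoned with Pb(OAc)2 (Lindlar catalyst), quinoline, EtOAc, rt
Reagents that add atoms: none
Why: Lindlar semihydrogenation adds H2 syn to the alkyne only, giving the (Z)-allylic alcohol required for strict chair control in step 9, while quinoline should hold back reduction of the vinyl group.

Step 7
Reactants: 11 (3E,6R,7Z,11S)-1-[(tert-butyldimethylsilyl)oxy]-3,11-dimethyltrideca-3,7,12-trien-6-ol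
Product: 12 (3E,6R,7Z,11S)-3,11-dimethyltrideca-3,7,12-triene-1,6-diol
Conditions: Bu4NF, THF, 0 °C to rt
Reagents that add atoms: none
Why: Fluoride-mediated desilylation should free the primary alcohol without affecting the alkenes or the allylic carbinol.

Step 8
Reactants: 12 (3E,6R,7Z,11S)-3,11-dimethyltrideca-3,7,12-triene-1,6-diol
Product: 13 (3E,6R,7Z,11S)-6-hydroxy-3,11-dimethyltrideca-3,7,12-trien-1-yl 4-methylbenzenesulfonate
Conditions: TsCl (1.05 equiv), Et3N, DMAP (cat.), CH2Cl2, −10 °C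
Reagents that add atoms: 4-methylbenzenesulfonyl chloride Cc1ccc(cc1)S(Cl)(=O)=O
Why: Sulfonylation at low temperature should be selective for the unhindered primary hydroxyl over the secondary allylic one, installing the leaving group for ring closure.

Step 9
Reactants: 13 (3E,6R,7Z,11S)-6-hydroxy-3,11-dimethyltrideca-3,7,12-trien-1-yl 4-methylbenzenesulfonate
Product: 16 (1R,2S,3R)-3-ethenyl-3-methyl-2-[(3S)-3-methylpent-4-en-1-yl]cyclopentane-1-carbaldehyde, via potassium alkoxide 14 (not isolated), via potassium enolate 15 (not isolated)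
Conditions: KH, 18-crown-6, THF (high dilution), 0 °C to 50 °C; then pH 7 buffer
Reagents that add atoms: none
Why: Deprotonation gives alkoxide 14, whose [3,3]-sigmatropic shift (anionic oxy-Cope rearrangement) through a chair transition state forms the bond between the quaternary carbon and the future fusion CH and releases the (E)-aldehyde enolate 15, which displaces the primary tosylate to close the cyclopentane. The closest known reaction type is the tandem anionic oxy-Cope rearrangement/enolate alkylation. The sigmatropic event closes no ring; the five-membered ring closes by 5-(enolexo)-exo-tet C-alkylation. The quaternary and the adjacent tertiary stereocentres are set together by the chair: the (E)-trisubstituted alkene puts methyl axial, the (Z)-alkene puts the pentenyl chain axial, and the (R)-carbinol fixes the absolute sense because its oxido group must sit equatorial to avoid a 1,3-diaxial clash with that chain; the formyl-bearing centre is epimerisable and should settle trans to its neighbour (it is equilibrated again in step 10). The step needs the [3,3] shift to outrun alkoxide fragmentation and C-alkylation to outrun O-alkylation: the crown-ether-separated potassium alkoxide accelerates the concerted shift, O-alkylation of the (E)-enolate or direct Williamson closure of 14 would each require a seven-membered ring containing a trans double bond, and high dilution suppresses intermolecular aldol reaction.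

Step 10
Reactants: 16 (1R,2S,3R)-3-ethenyl-3-methyl-2-[(3S)-3-methylpent-4-en-1-yl]cyclopentane-1-carbaldehyde
Product: 17 (1R,2S,3R)-1-ethenyl-3-ethynyl-1-methyl-2-[(3S)-3-methylpent-4-en-1-yl]cyclopentane
Conditions: K2CO3, MeOH, rt (equilibration); then dimethyl (1-diazo-2-oxopropyl)phosphonate, rt
Reagents that add atoms: dimethyl (1-diazo-2-oxopropyl)phosphonate CC(=O)C(=[N+]=[N-])P(=O)(OC)OC
Why: Carbonate should first equilibrate the formyl-bearing carbon to the trans arrangement relative to the neighbouring chain, and Ohira–Bestmann homologation then locks that centre as a non-epimerisable alkyne.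

Step 11
Reactants: 17 (1R,2S,3R)-1-ethenyl-3-ethynyl-1-methyl-2-[(3S)-3-methylpent-4-en-1-yl]cyclopentane
Product: 19 methyl 3-{(1R,2S,3R)-3-ethenyl-3-methyl-2-[(3S)-3-methylpent-4-en-1-yl]cyclopentyl}prop-2-ynoate, via lithium acetylide 18 (not isolated)
Conditions: n-BuLi, THF, −78 °C; then ClCO2Me, −78 to 0 °C
Reagents that add atoms: methyl chloroformate COC(Cl)=O
Why: Deprotonation of the terminal alkyne and C-acylation of the acetylide with the chloroformate should give the ynoate, no other acidic or electrophilic site being present.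

Step 12
Reactants: 19 methyl 3-{(1R,2S,3R)-3-ethenyl-3-methyl-2-[(3S)-3-methylpent-4-en-1-yl]cyclopentyl}prop-2-ynoate
Product: 20 methyl (2Z)-3-{(1R,2S,3R)-3-ethenyl-3-methyl-2-[(3S)-3-methylpent-4-en-1-yl]cyclopentyl}but-2-enoate
Conditions: Me2CuLi (from MeLi and CuI), THF, −78 °C; aq. NH4Cl at −78 °C
Reagents that add atoms: lithium dimethylcuprate [Li+].C[Cu-]C
Why: Syn-carbocupration of the ynoate at −78 °C and protonation with retention place the new methyl cis to hydrogen, so the ring carbon and the ester should end up cis, which is the (Z)-trisubstituted geometry of the target.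

Step 13
Reactants: 20 methyl (2Z)-3-{(1R,2S,3R)-3-ethenyl-3-methyl-2-[(3S)-3-methylpent-4-en-1-yl]cyclopentyl}but-2-enoate
Product: 21 methyl (2Z)-3-[(1R,3aR,6S,8aS)-3a,6-dimethyl-1,2,3,3a,6,7,8,8a-octahydroazulen-1-yl]but-2-enoate
Conditions: second-generation Grubbs catalyst (H2IMes)(PCy3)Cl2Ru=CHPh (cat.), CH2Cl2 (high dilution), 40 °C
Reagents that add atoms: none
Why: Ring-closing metathesis should join the two vinyl groups, the only reactive alkenes (the trisubstituted enoate is inert), closing the seven-membered ring trans-fused to the cyclopentane with loss of ethene.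

Step 14
Reactants: 21 methyl (2Z)-3-[(1R,3aR,6S,8aS)-3a,6-dimethyl-1,2,3,3a,6,7,8,8a-octahydroazulen-1-yl]but-2-enoate
Product: 23 methyl (2Z)-3-[(1R,3aS,4S,5S,6R,8aS)-5,6-epoxy-4-hydroxy-3a,6-dimethyldecahydroazulen-1-yl]but-2-enoate, via allylic hydroperoxide 22 (not isolated)
Conditions: O2, visible light, tetraphenylporphyrin (cat.), CH2Cl2, −10 °C; then Ti(OiPr)4 (cat.), 4 Å molecular sieves, −10 °C to rt
Reagents that add atoms: dioxygen O=O
Why: In the Schenck ene reaction singlet oxygen can abstract only the single allylic hydrogen at C-6, which lies on the face opposite the angular methyl, so the hydroperoxide should form at C-4 on that face with the double bond moved to C-5/C-6, and titanium-mediated oxygen transfer then epoxidises this alkene syn to the resulting hydroxyl.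

Step 15
Reactants: 23 methyl (2Z)-3-[(1R,3aS,4S,5S,6R,8aS)-5,6-epoxy-4-hydroxy-3a,6-dimethyldecahydroazulen-1-yl]but-2-enoate
Product: 24 (2Z)-3-[(1R,3aS,4S,5S,6R,8aS)-5,6-epoxy-4-hydroxy-3a,6-dimethyldecahydroazulen-1-yl]but-2-en-1-ol
Conditions: iBu2AlH (excess), CH2Cl2, −78 °C; Rochelle salt work-up
Reagents that add atoms: none
Why: 1,2-Reduction of the enoate by the aluminium hydride at −78 °C should give the (Z)-allylic alcohol while the hindered trisubstituted epoxide survives.

Step 16
Reactants: 24 (2Z)-3-[(1R,3aS,4S,5S,6R,8aS)-5,6-epoxy-4-hydroxy-3a,6-dimethyldecahydroazulen-1-yl]but-2-en-1-ol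
Product: 26 (3E,5Z)-6-[(1R,3aS,4S,5S,6R,8aS)-5,6-epoxy-4-hydroxy-3a,6-dimethyldecahydroazulen-1-yl]hepta-3,5-dien-2-one, via enal 25 (not isolated)
Conditions: MnO2, Ph3P=CHC(O)CH3, CH2Cl2, rt
Reagents that add atoms: 1-(triphenylphosphoranylidene)propan-2-one CC(=O)C=P(c1ccccc1)(c1ccccc1)c1ccccc1
Why: MnO2 oxidises only the allylic primary alcohol (the epoxy alcohol is not allylic), and the stabilised ylide should trap the enal at once in an (E)-selective Wittig reaction before the (Z)-enal can isomerise.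

Step 17
Reactants: 26 (3E,5Z)-6-[(1R,3aS,4S,5S,6R,8aS)-5,6-epoxy-4-hydroxy-3a,6-dimethyldecahydroazulen-1-yl]hepta-3,5-dien-2-one
Product: 27 (1R,3aS,4S,5S,6R,8aS)-5,6-epoxy-1-[(2Z,4E)-6-hydroxy-6-methylhepta-2,4-dien-2-yl]-3a,6-dimethyldecahydroazulen-4-ol
Conditions: MeLi (excess), THF, −78 °C
Reagents that add atoms: methyllithium [Li]C
Why: Methyllithium should add 1,2 to the dienone carbonyl (the free hydroxyl is merely deprotonated), giving the tertiary allylic alcohol without opening the epoxide at low temperature.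

Step 18
Reactants: 27 (1R,3aS,4S,5S,6R,8aS)-5,6-epoxy-1-[(2Z,4E)-6-hydroxy-6-methylhepta-2,4-dien-2-yl]-3a,6-dimethyldecahydroazulen-4-ol
Product: 28 (1R,3aS,4S,5S,6R,8aS)-5,6-epoxy-1-[(2Z,4E)-6-hydroxy-6-methylhepta-2,4-dien-2-yl]-3a,6-dimethyldecahydroazulen-4-yl acetate (CNP0265175.1)
Conditions: Ac2O (1.2 equiv), pyridine, DMAP (cat.), CH2Cl2, 0 °C
Reagents that add atoms: acetic anhydride CC(=O)OC(C)=O
Why: DMAP-catalysed acetylation should take the secondary hydroxyl selectively, the tertiary allylic alcohol being too hindered to react at 0 °C with a near-stoichiometric amount of anhydride.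

Compound list
1 | tert-butyl(but-3-yn-1-yloxy)dimethylsilane | C#CCCO[Si](C)(C)C(C)(C)C | starting material
2 | (E)-{4-[(tert-butyldimethylsilyl)oxy]-2-methylbut-1-en-1-yl}dimethylalane | C[Al](C)/C=C(\C)CCO[Si](C)(C)C(C)(C)C | intermediate
3 | (E)-6-[(tert-butyldimethylsilyl)oxy]-4-methylhex-3-en-1-ol | OCC/C=C(\C)CCO[Si](C)(C)C(C)(C)C | intermediate
4 | (E)-6-[(tert-butyldimethylsilyl)oxy]-4-methylhex-3-enal | O=CC/C=C(\C)CCO[Si](C)(C)C(C)(C)C | intermediate
5 | (S)-3,7-dimethylocta-1,6-diene [(S)-β-citronellene] | C=C[C@@H](C)CCC=C(C)C | starting material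
6 | 3,3-dimethyl-5-[(3S)-3-methylpent-4-en-1-yl]-1,2,4-trioxolane (ozonide) | CC1(C)OOC(CC[C@H](C)C=C)O1 | intermediate
7 | (4S)-4-methylhex-5-enal | C=C[C@@H](C)CCC=O | intermediate
8 | (3S)-3-methylhept-1-en-6-yne | C=C[C@@H](C)CCC#C | intermediate
9 | ethyl[(5S)-5-methylhept-6-en-1-yn-1-yl]zinc | CC[Zn]C#CCC[C@H](C)C=C | intermediate
10 | (3E,6R,11S)-1-[(tert-butyldimethylsilyl)oxy]-3,11-dimethyltrideca-3,12-dien-7-yn-6-ol | C=C[C@@H](C)CCC#C[C@H](O)C/C=C(\C)CCO[Si](C)(C)C(C)(C)C | intermediate
11 | (3E,6R,7Z,11S)-1-[(tert-butyldimethylsilyl)oxy]-3,11-dimethyltrideca-3,7,12-trien-6-ol | C=C[C@@H](C)CC/C=C\[C@H](O)C/C=C(\C)CCO[Si](C)(C)C(C)(C)C | intermediate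
12 | (3E,6R,7Z,11S)-3,11-dimethyltrideca-3,7,12-triene-1,6-diol | C=C[C@@H](C)CC/C=C\[C@H](O)C/C=C(\C)CCO | intermediate
13 | (3E,6R,7Z,11S)-6-hydroxy-3,11-dimethyltrideca-3,7,12-trien-1-yl 4-methylbenzenesulfonate | C=C[C@@H](C)CC/C=C\[C@H](O)C/C=C(\C)CCOS(=O)(=O)c1ccc(C)cc1 | intermediate
14 | potassium alkoxide of 13 | [K+].C=C[C@@H](C)CC/C=C\[C@H]([O-])C/C=C(\C)CCOS(=O)(=O)c1ccc(C)cc1 | intermediate
15 | potassium (E)-enolate of (3S,4R)-4-methyl-3-[(3S)-3-methylpent-4-en-1-yl]-4-[2-(tosyloxy)ethyl]hex-5-enal | [K+].C=C[C@@H](C)CC[C@@H](/C=C/[O-])[C@](CCOS(=O)(=O)c1ccc(C)cc1)(C=C)C | intermediate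
16 | (1R,2S,3R)-3-ethenyl-3-methyl-2-[(3S)-3-methylpent-4-en-1-yl]cyclopentane-1-carbaldehyde | C=C[C@@H](C)CC[C@H]1[C@H](C=O)CC[C@@]1(C=C)C | intermediate
17 | (1R,2S,3R)-1-ethenyl-3-ethynyl-1-methyl-2-[(3S)-3-methylpent-4-en-1-yl]cyclopentane | C=C[C@@H](C)CC[C@H]1[C@H](C#C)CC[C@@]1(C=C)C | intermediate
18 | lithium acetylide of 17 | C=C[C@@H](C)CC[C@H]1[C@H](C#C[Li])CC[C@@]1(C=C)C | intermediate
19 | methyl 3-{(1R,2S,3R)-3-ethenyl-3-methyl-2-[(3S)-3-methylpent-4-en-1-yl]cyclopentyl}prop-2-ynoate | C=C[C@@H](C)CC[C@H]1[C@H](C#CC(=O)OC)CC[C@@]1(C=C)C | intermediate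
20 | methyl (2Z)-3-{(1R,2S,3R)-3-ethenyl-3-methyl-2-[(3S)-3-methylpent-4-en-1-yl]cyclopentyl}but-2-enoate | C=C[C@@H](C)CC[C@H]1[C@H](/C(C)=C\C(=O)OC)CC[C@@]1(C=C)C | intermediate
21 | methyl (2Z)-3-[(1R,3aR,6S,8aS)-3a,6-dimethyl-1,2,3,3a,6,7,8,8a-octahydroazulen-1-yl]but-2-enoate | C1=C[C@@H](C)CC[C@H]2[C@H](/C(C)=C\C(=O)OC)CC[C@]12C | intermediate
22 | methyl (2Z)-3-[(1R,3aS,4R,8aS)-4-hydroperoxy-3a,6-dimethyl-1,2,3,3a,4,7,8,8a-octahydroazulen-1-yl]but-2-enoate | OO[C@@H]1C=C(C)CC[C@H]2[C@H](/C(C)=C\C(=O)OC)CC[C@]12C | intermediate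
23 | methyl (2Z)-3-[(1R,3aS,4S,5S,6R,8aS)-5,6-epoxy-4-hydroxy-3a,6-dimethyldecahydroazulen-1-yl]but-2-enoate | O[C@@H]1[C@@H]2O[C@]2(C)CC[C@H]2[C@H](/C(C)=C\C(=O)OC)CC[C@]12C | intermediate
24 | (2Z)-3-[(1R,3aS,4S,5S,6R,8aS)-5,6-epoxy-4-hydroxy-3a,6-dimethyldecahydroazulen-1-yl]but-2-en-1-ol | O[C@@H]1[C@@H]2O[C@]2(C)CC[C@H]2[C@H](/C(C)=C\CO)CC[C@]12C | intermediate
25 | (2Z)-3-[(1R,3aS,4S,5S,6R,8aS)-5,6-epoxy-4-hydroxy-3a,6-dimethyldecahydroazulen-1-yl]but-2-enal | O[C@@H]1[C@@H]2O[C@]2(C)CC[C@H]2[C@H](/C(C)=C\C=O)CC[C@]12C | intermediate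
26 | (3E,5Z)-6-[(1R,3aS,4S,5S,6R,8aS)-5,6-epoxy-4-hydroxy-3a,6-dimethyldecahydroazulen-1-yl]hepta-3,5-dien-2-one | O[C@@H]1[C@@H]2O[C@]2(C)CC[C@H]2[C@H](/C(C)=C\C=C\C(C)=O)CC[C@]12C | intermediate
27 | (1R,3aS,4S,5S,6R,8aS)-5,6-epoxy-1-[(2Z,4E)-6-hydroxy-6-methylhepta-2,4-dien-2-yl]-3a,6-dimethyldecahydroazulen-4-ol | O[C@@H]1[C@@H]2O[C@]2(C)CC[C@H]2[C@H](/C(C)=C\C=C\C(C)(C)O)CC[C@]12C | intermediate
28 | (1R,3aS,4S,5S,6R,8aS)-5,6-epoxy-1-[(2Z,4E)-6-hydroxy-6-methylhepta-2,4-dien-2-yl]-3a,6-dimethyldecahydroazulen-4-yl acetate (CNP0265175.1) | CC(=O)O[C@@H]1[C@@H]2O[C@]2(C)CC[C@H]2[C@H](/C(C)=C\C=C\C(C)(C)O)CC[C@]12C | target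

Total step count: 18. Longest linear sequence: 16 steps (steps 1, 2 and 5 to 18; steps 3 and 4 make the second fragment).

Steps most likely to fail

Step 9. The alkoxide may fragment heterolytically (loss of the allyl unit) instead of rearranging, or the aldehyde enolate may be consumed by aldol reaction or proton transfer before it cyclises. The fallback separates the two bond formations and avoids the alkoxide. It sets out from 11: the carbinol is silylated (TMSCl, imidazole) to the bis-silyl ether F1, which is heated (xylene, 200 °C, sealed tube) so that the neutral silyloxy-Cope rearrangement gives the silyl enol ether F2 through the same chair. Mild acid hydrolysis then gives the aldehyde F3, Bu4NF the hydroxy aldehyde F4, and I2/PPh3/imidazole (Appel conditions) the iodo aldehyde F5. Amine-catalysed intramolecular enamine α-alkylation (α-methylproline, Et3N) closes the ring, and the fallback returns to the route at 16.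

Step 14. The ene reaction of a cis-disubstituted alkene flanked by a quaternary carbon may be too slow, leading to incomplete conversion or photodegradation, and the oxygen transfer may lose facial control. The fallback sets out from 21: mCPBA should epoxidise the ring alkene on the face opposite both methyl groups to give the epoxide F6. Et2Al-TMP (from Et2AlCl and LiTMP) then effects syn-elimination through the same C-6 hydrogen to give the allylic alcohol F7. Hydroxyl-directed epoxidation with VO(acac)2/tBuOOH brings the fallback back to the route at 23.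

Step 5. The β,γ-double bond of 4 may migrate into conjugation or the aldehyde may self-condense under the zinc/titanium conditions, and enantiofacial control may be incomplete. The fallback sets out from 8 and 4: the lithium acetylide of 8 (n-BuLi, THF, −78 °C) adds to 4 to give the epimeric alcohol F8, and Dess–Martin oxidation gives the ynone F9. Noyori transfer hydrogenation with RuCl[(R,R)-TsDPEN](p-cymene) in iPrOH (the catalyst enantiomer that gives the (R)-carbinol) returns the fallback to the route at 10.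

Further compounds
F1 | step 9 | (3E,6R,7Z,11S)-1-[(tert-butyldimethylsilyl)oxy]-3,11-dimethyl-6-[(trimethylsilyl)oxy]trideca-3,7,12-triene | C=C[C@@H](C)CC/C=C\[C@H](O[Si](C)(C)C)C/C=C(\C)CCO[Si](C)(C)C(C)(C)C
F2 | step 9 | (1E,3S,4R)-4-{2-[(tert-butyldimethylsilyl)oxy]ethyl}-4-methyl-3-[(3S)-3-methylpent-4-en-1-yl]-1-[(trimethylsilyl)oxy]hexa-1,5-diene | C=C[C@@H](C)CC[C@@H](/C=C/O[Si](C)(C)C)[C@](CCO[Si](C)(C)C(C)(C)C)(C=C)C
F3 | step 9 | (3S,4R)-4-{2-[(tert-butyldimethylsilyl)oxy]ethyl}-4-methyl-3-[(3S)-3-methylpent-4-en-1-yl]hex-5-enal | C=C[C@@H](C)CC[C@@H](CC=O)[C@](CCO[Si](C)(C)C(C)(C)C)(C=C)C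
F4 | step 9 | (3S,4R)-4-(2-hydroxyethyl)-4-methyl-3-[(3S)-3-methylpent-4-en-1-yl]hex-5-enal | C=C[C@@H](C)CC[C@@H](CC=O)[C@](CCO)(C=C)C
F5 | step 9 | (3S,4R)-4-(2-iodoethyl)-4-methyl-3-[(3S)-3-methylpent-4-en-1-yl]hex-5-enal | C=C[C@@H](C)CC[C@@H](CC=O)[C@](CCI)(C=C)C
F6 | step 14 | methyl (2Z)-3-[(1R,3aS,4S,5R,6S,8aS)-4,5-epoxy-3a,6-dimethyldecahydroazulen-1-yl]but-2-enoate | C[C@H]1CC[C@H]2[C@H](/C(C)=C\C(=O)OC)CC[C@]2(C)[C@@H]3O[C@H]13
F7 | step 14 | methyl (2Z)-3-[(1R,3aS,4R,8aS)-4-hydroxy-3a,6-dimethyl-1,2,3,3a,4,7,8,8a-octahydroazulen-1-yl]but-2-enoate | O[C@@H]1C=C(C)CC[C@H]2[C@H](/C(C)=C\C(=O)OC)CC[C@]12C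
F8 | step 5 | (3E,6RS,11S)-1-[(tert-butyldimethylsilyl)oxy]-3,11-dimethyltrideca-3,12-dien-7-yn-6-ol (both carbinol epimers) | C=C[C@@H](C)CCC#CC(O)C/C=C(\C)CCO[Si](C)(C)C(C)(C)C
F9 | step 5 | (3E,11S)-1-[(tert-butyldimethylsilyl)oxy]-3,11-dimethyltrideca-3,12-dien-7-yn-6-one | C=C[C@@H](C)CCC#CC(=O)C/C=C(\C)CCO[Si](C)(C)C(C)(C)C
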